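**Plan**

- Cuts (cembrane numbering: ring C1–C14, propenoate C15–C17, oxolane oxygen between C4 and C7): C3 carbinol from the ketone; lactone O–C16 and C13 acetate from an acetonide methyl ester; C1–C2 (the 14-membered ring) from a seco allylic carbonate/β-keto ester; C2–C3 and C1–C15 from a C3/C1 dialdehyde; C9–C10 from a Grignard reagent and an epoxide; C12–C13 by crotylboration; O–C7 by epoxy-alcohol opening.
- Forward order: oxolane ring (step 2), chain joined at C9–C10 (step 9), termini armed at C1 and then C3 (steps 10–14), carbocycle (step 15), γ-lactone (step 17), C3 carbinol last (step 19).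
- Stereochemistry: C4 from (S)-linalool; C7/C8 from Sharpless epoxidation and invertive 5-exo opening; C14 from (R)-glyceraldehyde acetonide; C12/C13 from reagent-controlled (Z)-crotylboration; C1 from the chiral amine of the key step, supported by C14; C3 from chelate-controlled hydride delivery.
- Enabling feature: C1 is the allylic methine between acrylate carbon C15 and C2, and C2 is the only enolisable position of the C3 ketone because the oxolane carbon C4 is fully substituted. One allyl electrophile therefore meets one enolate.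

Key step: step 15

Remark: C1 in 22–24 and C2 in 25–26 are carried as epimeric mixtures, since both centres are reset or destroyed; their SMILES leave them undefined.
Remark: (S)-linalool is taken as enantio-enriched material; its antipode ends up as a diastereomer of 4 and is removed there.

**Route**

Step 1
Reactants: 1 (S)-linalool
Product: 2 (2E,6S)-2,6-dimethylocta-2,7-diene-1,6-diol
Conditions: SeO2 (cat.), t-BuOOH, salicylic acid (cat.), CH2Cl2, rt
Reagents that add atoms: tert-butyl hydroperoxide, CC(C)(C)OO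
Why: Riley allylic oxidation (ene reaction, then [2,3]-shift) should hydroxylate the (E)-methyl group of the electron-rich trisubstituted alkene, the vinyl group having no allylic hydrogen and the carbinol centre being untouched.

Step 2
Reactants: 2 (2E,6S)-2,6-dimethylocta-2,7-diene-1,6-diol
Product: 4 (2S)-2-[(2R,5S)-5-ethenyl-5-methyloxolan-2-yl]propane-1,2-diol, via epoxy alcohol 3 (not isolated)
Conditions: Ti(OiPr)4 (20 mol %), L-(+)-diethyl tartrate (24 mol %), t-BuOOH, 4 Å MS, CH2Cl2, −20 °C, then rt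
Reagents that add atoms: tert-butyl hydroperoxide, CC(C)(C)OO
Why: Sharpless asymmetric epoxidation of the primary (E)-allylic alcohol with the L-(+)-tartrate should give the (2S,3S)-epoxy alcohol, which the tertiary hydroxyl, assisted by the titanium alkoxide, opens 5-exo-tet at the epoxide carbon remote from the hydroxymethyl group with inversion (7R) while the C8–O bond is retained (8S).

Step 3
Reactants: 4 (2S)-2-[(2R,5S)-5-ethenyl-5-methyloxolan-2-yl]propane-1,2-diol
Product: 6 (2S,5R)-2-ethenyl-2-methyl-5-[(2S)-2-methyloxiran-2-yl]oxolane, via primary tosylate 5 (not isolated)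
Conditions: NaH, N-tosylimidazole, THF, 0 °C → rt
Reagents that add atoms: none
Why: Selective sulfonylation of the primary alkoxide followed by Williamson closure by the tertiary alkoxide should give the 2,2-disubstituted epoxide without breaking the C8–O bond, so 8S is kept.

Step 4
Reactants: 7 (R)-2,2-dimethyl-1,3-dioxolane-4-carbaldehyde
Product: 9 (1R,2S)-1-[(4R)-2,2-dimethyl-1,3-dioxolan-4-yl]-2-methylbut-3-en-1-ol, via borinate ester 8 (not isolated)
Conditions: (Z)-crotyl-B(Ipc)2 [made in the flask from cis-2-butene, n-BuLi, KOt-Bu, (+)-Ipc2BOMe, BF3·OEt2], THF–Et2O, −78 °C; then NaOH, H2O2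
Reagents that add atoms: (Z)-crotyldiisopinocampheylborane of the (−)-α-pinene series (crotyl group from cis-2-butene), C/C=C\CB([C@H]1C[C@H]2C[C@@H]([C@@H]1C)C2(C)C)[C@H]3C[C@H]4C[C@@H]([C@@H]3C)C4(C)C
Why: Brown crotylboration through a closed chair transition state should give the 12,13-syn pair from the (Z)-crotyl geometry, while the isopinocampheyl groups of the (−)-α-pinene series direct attack to the Re face of the aldehyde against its Felkin preference (13R, 13,14-syn), C14 coming unchanged from 7.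

Step 5
Reactants: 9 (1R,2S)-1-[(4R)-2,2-dimethyl-1,3-dioxolan-4-yl]-2-methylbut-3-en-1-ol
Product: 10 [(4R,5R)-5-[(2S)-but-3-en-2-yl]-2,2-dimethyl-1,3-dioxolan-4-yl]methanol
Conditions: p-TsOH·H2O (cat.), acetone, rt
Reagents that add atoms: none
Why: Acid-catalysed acetonide migration under thermodynamic control should favour the trans-4,5-disubstituted dioxolane of the threo 13,14-diol and free the primary C1 hydroxyl, whereas the erythro by-product of step 4 cannot form a comparably stable internal acetal and is separated here.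

Step 6
Reactants: 10 [(4R,5R)-5-[(2S)-but-3-en-2-yl]-2,2-dimethyl-1,3-dioxolan-4-yl]methanol
Product: 11 {[(4R,5R)-5-[(2S)-but-3-en-2-yl]-2,2-dimethyl-1,3-dioxolan-4-yl]methoxy}triethylsilane
Conditions: TESCl, imidazole, CH2Cl2, 0 °C
Reagents that add atoms: chlorotriethylsilane, CC[Si](Cl)(CC)CC
Why: Standard silylation of the primary alcohol gives an ether that tolerates the organomagnesium step and can later be oxidised directly.

Step 7
Reactants: 11 {[(4R,5R)-5-[(2S)-but-3-en-2-yl]-2,2-dimethyl-1,3-dioxolan-4-yl]methoxy}triethylsilane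
Product: 13 (3S)-3-[(4R,5R)-2,2-dimethyl-5-{[(triethylsilyl)oxy]methyl}-1,3-dioxolan-4-yl]butan-1-ol, via alkylborane 12 (not isolated)
Conditions: 9-BBN, THF, 0 °C → rt; then NaOH, H2O2, 0 °C
Reagents that add atoms: hydrogen peroxide, OO
Why: Anti-Markovnikov hydroboration–oxidation of the terminal alkene should place the hydroxyl on C10 without touching C12.

Step 8
Reactants: 13 (3S)-3-[(4R,5R)-2,2-dimethyl-5-{[(triethylsilyl)oxy]methyl}-1,3-dioxolan-4-yl]butan-1-ol
Product: 14 {[(4R,5R)-5-[(2S)-4-bromobutan-2-yl]-2,2-dimethyl-1,3-dioxolan-4-yl]methoxy}triethylsilane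
Conditions: CBr4, PPh3, CH2Cl2, 0 °C
Reagents that add atoms: carbon tetrabromide, BrC(Br)(Br)Br
Why: The Appel reaction converts the primary alcohol into the bromide under neutral conditions that spare the acetonide and the silyl ether.

Step 9
Reactants: 14 {[(4R,5R)-5-[(2S)-4-bromobutan-2-yl]-2,2-dimethyl-1,3-dioxolan-4-yl]methoxy}triethylsilane; 6 (2S,5R)-2-ethenyl-2-methyl-5-[(2S)-2-methyloxiran-2-yl]oxolane
Product: 17 (2S,6S)-2-[(2R,5S)-5-ethenyl-5-methyloxolan-2-yl]-6-[(4R,5R)-2,2-dimethyl-5-{[(triethylsilyl)oxy]methyl}-1,3-dioxolan-4-yl]heptan-2-yl acetate, via Grignard reagent 15 (not isolated), via magnesium alkoxide 16 (not isolated)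
Conditions: Mg, THF, 40 °C; then 6, CuI (10 mol %), −30 → 0 °C; then Ac2O, DMAP, 0 °C → rt
Reagents that add atoms: acetic anhydride, CC(=O)OC(C)=O
Why: Copper-catalysed Grignard opening of the 2,2-disubstituted epoxide at its CH2 terminus should form C9–C10 with C8 untouched, and acetylation of the tertiary magnesium alkoxide in the same flask installs the C8 acetate of the target and prevents hemiketal formation with the later C3 carbonyl.

Step 10
Reactants: 17 (2S,6S)-2-[(2R,5S)-5-ethenyl-5-methyloxolan-2-yl]-6-[(4R,5R)-2,2-dimethyl-5-{[(triethylsilyl)oxy]methyl}-1,3-dioxolan-4-yl]heptan-2-yl acetate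
Product: 19 (2S,5R)-5-[(2S,6S)-2-acetoxy-6-[(4R,5R)-2,2-dimethyl-5-{[(triethylsilyl)oxy]methyl}-1,3-dioxolan-4-yl]heptan-2-yl]-2-methyloxolane-2-carbaldehyde, via ozonide 18 (not isolated)
Conditions: O3, CH2Cl2, −78 °C; then PPh3
Reagents that add atoms: ozone, [O-][O+]=O
Why: Ozonolysis with reductive work-up cleaves the only alkene and gives the non-enolisable C3 aldehyde on the fully substituted C4.

Step 11
Reactants: 19 (2S,5R)-5-[(2S,6S)-2-acetoxy-6-[(4R,5R)-2,2-dimethyl-5-{[(triethylsilyl)oxy]methyl}-1,3-dioxolan-4-yl]heptan-2-yl]-2-methyloxolane-2-carbaldehyde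
Product: 20 (4S,5R)-5-[(2S,6S)-6-acetoxy-6-[(2R,5S)-5-formyl-5-methyloxolan-2-yl]heptan-2-yl]-2,2-dimethyl-1,3-dioxolane-4-carbaldehyde
Conditions: (COCl)2, DMSO, CH2Cl2, −78 → −30 °C; then Et3N, −78 °C → rt
Reagents that add atoms: none
Why: Swern conditions are known to turn primary triethylsilyl ethers directly into aldehydes (chlorosulfonium-induced desilylation, then oxidation), and the trans-dioxolane is the thermodynamically preferred arrangement at C14, so epimerisation is not expected.

Step 12
Reactants: 20 (4S,5R)-5-[(2S,6S)-6-acetoxy-6-[(2R,5S)-5-formyl-5-methyloxolan-2-yl]heptan-2-yl]-2,2-dimethyl-1,3-dioxolane-4-carbaldehyde; 21 methyl acrylate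
Product: 22 Morita–Baylis–Hillman alcohol, methyl 2-[hydroxy(dioxolanyl)methyl]prop-2-enoate still carrying the C3 aldehyde (C1 epimers; other centres as in 20)
Conditions: DABCO, 1,4-dioxane–H2O (1:1), rt
Reagents that add atoms: none
Why: The Morita–Baylis–Hillman reaction should take place only at the unhindered, oxygen-activated C1 aldehyde, the C3 aldehyde on the fully substituted C4 being neopentyl-like and inert to the bulky ammonium enolate; both C1 epimers are usable.

Step 13
Reactants: 22 Morita–Baylis–Hillman alcohol (C1 epimers)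
Product: 23 Morita–Baylis–Hillman tert-butyl carbonate carrying the C3 aldehyde (C1 epimers; other centres as in 20)
Conditions: Boc2O, DMAP (10 mol %), CH2Cl2, 0 °C
Reagents that add atoms: di-tert-butyl dicarbonate, CC(C)(C)OC(=O)OC(=O)OC(C)(C)C
Why: DMAP-catalysed carbonate formation is the standard activation of such allylic alcohols, and the C3 aldehyde, having no α-hydrogen, cannot be trapped as an enol carbonate.

Step 14
Reactants: 23 Morita–Baylis–Hillman tert-butyl carbonate carrying the C3 aldehyde (C1 epimers)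
Product: 24 seco allyl β-keto ester, methyl 1-(tert-butoxycarbonyloxy)-8-acetoxy-4,7-epoxy-13,14-(isopropylidenedioxy)-3-oxo-2-(prop-2-enyloxycarbonyl)-1,2-secocembr-15(17)-en-16-oate (C1 epimers; other centres as in 20)
Conditions: allyl diazoacetate, SnCl2 (20 mol %), CH2Cl2, rt
Reagents that add atoms: allyl diazoacetate, C=CCOC(=O)C=[N+]=[N-]
Why: Roskamp homologation (Lewis-acid-promoted addition of the diazo ester, 1,2-hydride shift, loss of N2) makes the β-keto ester under non-basic conditions that leave the allylic carbonate alone, and it is placed last so that the acidic β-keto ester never meets DABCO, methyl acrylate or Boc2O/DMAP.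

Step 15
Reactants: 24 seco allyl β-keto ester (C1 epimers)
Product: 25 macrocyclic β-keto ester, methyl (1S,4S,7R,8S,12S,13R,14R)-8-acetoxy-4,7-epoxy-13,14-(isopropylidenedioxy)-3-oxo-2-(prop-2-enyloxycarbonyl)cembr-15(17)-en-16-oate (C2 epimers)
Conditions: (DHQ)2PHAL or (DHQD)2PHAL (hydroquinine or hydroquinidine 1,4-phthalazinediyl diether, 20 mol %; the pseudoenantiomer that leads to the 1S configuration), PhMe, 50 °C, syringe-pump addition of 24 (final 1 mM)
Reagents that add atoms: none
Why: Proposed new method: the tertiary amine adds to C17 and expels the carbonate from C1 (first SN2′ step), the carbonate loses CO2, the tert-butoxide deprotonates C2 (the only enolisable position), and the enolate carbon attacks C1 of the allylammonium ion (second SN2′ step), releasing the amine and restoring the 2-methylene ester. The closest known reactions are the intermolecular cinchona-amine-catalysed asymmetric allylic alkylations of Morita–Baylis–Hillman carbonates with β-keto esters and their intramolecular versions that close five- and six-membered rings. The 14-membered carbocycle closes in a 14-exo-trig mode, C2 adding to trigonal C1 with the C1=C15 bond outside the new ring. C1 (1S) is set by the face of the ion pair left open by the cinchona-derived amine, and C14 should reinforce it because allylic 1,3-strain holds H14 in the plane of the allyl unit so that the C13 branch shields the opposite face; C2 forms as a mixture and is erased in step 16. The step needs C- over O-alkylation and attack at C1 instead of C17, which the soft stabilised enolate and the position of the ammonium group secure. It also needs ring closure to beat chain growth, which rests on high dilution and on the fact that electrophile and nucleophile are generated only pairwise at the catalyst, so their stationary concentration stays low.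

Step 16
Reactants: 25 macrocyclic β-keto ester (C2 epimers)
Product: 27 methyl (1S,4S,7R,8S,12S,13R,14R)-8-acetoxy-4,7-epoxy-13,14-(isopropylidenedioxy)-3-oxocembr-15(17)-en-16-oate, via β-keto acid 26 (not isolated)
Conditions: Pd(OAc)2 (5 mol %), PPh3, HCO2H, Et3N, THF, rt → 40 °C
Reagents that add atoms: none
Why: Palladium-catalysed deallylation–decarboxylation: zerovalent palladium formed in the flask ionises the allyl ester, formate reduces the allyl fragment to propene, and the β-keto acid loses CO2 on mild warming, while the 2-methylene ester carries no leaving group and C1 is not touched.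

Step 17
Reactants: 27 methyl (1S,4S,7R,8S,12S,13R,14R)-8-acetoxy-4,7-epoxy-13,14-(isopropylidenedioxy)-3-oxocembr-15(17)-en-16-oate
Product: 29 (1S,4S,7R,8S,12S,13R,14R)-8-acetoxy-4,7-epoxy-13-hydroxy-3-oxocembr-15(17)-en-16,14-olide, via diol ester 28 (not isolated)
Conditions: AcOH–H2O (4:1), 45 °C; then p-TsOH·H2O (cat.), CH2Cl2, rt
Reagents that add atoms: none
Why: Mild acid hydrolysis of the dioxolane followed by acid-catalysed lactonisation should give the γ-lactone through the C14 hydroxyl (five-membered closure being faster than the six-membered one through C13), under conditions too weak to ionise the tertiary acetate.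

Step 18
Reactants: 29 (1S,4S,7R,8S,12S,13R,14R)-8-acetoxy-4,7-epoxy-13-hydroxy-3-oxocembr-15(17)-en-16,14-olide
Product: 30 (1S,4S,7R,8S,12S,13R,14R)-8,13-diacetoxy-4,7-epoxy-3-oxocembr-15(17)-en-16,14-olide
Conditions: Ac2O, pyridine, DMAP (cat.), CH2Cl2, 0 °C → rt
Reagents that add atoms: acetic anhydride, CC(=O)OC(C)=O
Why: Acetylation of the only free hydroxyl (C13) is straightforward because C3 is still a ketone, so no differentiation of two secondary alcohols is needed.

Step 19
Reactants: 30 (1S,4S,7R,8S,12S,13R,14R)-8,13-diacetoxy-4,7-epoxy-3-oxocembr-15(17)-en-16,14-olide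
Product: 31 (1S,3R,4S,7R,8S,12S,13R,14R)-8,13-diacetoxy-4,7-epoxy-3-hydroxycembr-15(17)-en-16,14-olide (CID10479028)
Conditions: Zn(BH4)2, Et2O, −20 °C; then aq. NH4Cl
Reagents that add atoms: none
Why: Chelation-controlled reduction: zinc should bind the C3 carbonyl and the oxolane oxygen on C4, so hydride arrives on the chelate face that carries the C4 methyl group, away from ring carbons C5/C6 (3R), and this mild reagent at low temperature should spare the acetates and the unsaturated lactone.

**Compound list**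

1 | (S)-linalool, (3S)-3,7-dimethylocta-1,6-dien-3-ol | C=C[C@@](C)(O)CCC=C(C)C | starting material
2 | (2E,6S)-2,6-dimethylocta-2,7-diene-1,6-diol | C=C[C@@](C)(O)CC/C=C(\C)CO | intermediate
3 | [(2S,3S)-3-[(3S)-3-hydroxy-3-methylpent-4-en-1-yl]-2-methyloxiran-2-yl]methanol | C=C[C@@](C)(O)CC[C@@H]1O[C@@]1(C)CO | intermediate
4 | (2S)-2-[(2R,5S)-5-ethenyl-5-methyloxolan-2-yl]propane-1,2-diol | C=C[C@]1(C)CC[C@@H](O1)[C@@](C)(O)CO | intermediate
5 | (2S)-2-[(2R,5S)-5-ethenyl-5-methyloxolan-2-yl]-2-hydroxypropyl 4-methylbenzenesulfonate | C=C[C@]1(C)CC[C@@H](O1)[C@@](C)(O)COS(=O)(=O)c2ccc(C)cc2 | intermediate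
6 | (2S,5R)-2-ethenyl-2-methyl-5-[(2S)-2-methyloxiran-2-yl]oxolane | C=C[C@]1(C)CC[C@@H](O1)[C@]2(C)CO2 | intermediate
7 | (R)-2,2-dimethyl-1,3-dioxolane-4-carbaldehyde | O=C[C@H]1COC(C)(C)O1 | starting material
8 | diisopinocampheylborinate ester of 9 | C=C[C@H](C)[C@@H](OB([C@H]2C[C@H]3C[C@@H]([C@@H]2C)C3(C)C)[C@H]4C[C@H]5C[C@@H]([C@@H]4C)C5(C)C)[C@H]1COC(C)(C)O1 | intermediate
9 | (1R,2S)-1-[(4R)-2,2-dimethyl-1,3-dioxolan-4-yl]-2-methylbut-3-en-1-ol | C=C[C@H](C)[C@@H](O)[C@H]1COC(C)(C)O1 | intermediate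
10 | [(4R,5R)-5-[(2S)-but-3-en-2-yl]-2,2-dimethyl-1,3-dioxolan-4-yl]methanol | C=C[C@H](C)[C@H]1OC(C)(C)O[C@@H]1CO | intermediate
11 | {[(4R,5R)-5-[(2S)-but-3-en-2-yl]-2,2-dimethyl-1,3-dioxolan-4-yl]methoxy}triethylsilane | C=C[C@H](C)[C@H]1OC(C)(C)O[C@@H]1CO[Si](CC)(CC)CC | intermediate
12 | B-alkyl-9-borabicyclo[3.3.1]nonane formed from 11 (boron on C10) | C(CB1C2CCCC1CCC2)[C@H](C)[C@H]3OC(C)(C)O[C@@H]3CO[Si](CC)(CC)CC | intermediate
13 | (3S)-3-[(4R,5R)-2,2-dimethyl-5-{[(triethylsilyl)oxy]methyl}-1,3-dioxolan-4-yl]butan-1-ol | OCC[C@H](C)[C@H]1OC(C)(C)O[C@@H]1CO[Si](CC)(CC)CC | intermediate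
14 | {[(4R,5R)-5-[(2S)-4-bromobutan-2-yl]-2,2-dimethyl-1,3-dioxolan-4-yl]methoxy}triethylsilane | BrCC[C@H](C)[C@H]1OC(C)(C)O[C@@H]1CO[Si](CC)(CC)CC | intermediate
15 | Grignard reagent of 14 (C10–MgBr) | Br[Mg]CC[C@H](C)[C@H]1OC(C)(C)O[C@@H]1CO[Si](CC)(CC)CC | intermediate
16 | bromomagnesium C8 alkoxide of the coupled chain | C=C[C@]1(C)CC[C@@H](O1)[C@@](C)(O[Mg]Br)CCC[C@H](C)[C@H]2OC(C)(C)O[C@@H]2CO[Si](CC)(CC)CC | intermediate
17 | (2S,6S)-2-[(2R,5S)-5-ethenyl-5-methyloxolan-2-yl]-6-[(4R,5R)-2,2-dimethyl-5-{[(triethylsilyl)oxy]methyl}-1,3-dioxolan-4-yl]heptan-2-yl acetate | C=C[C@]1(C)CC[C@@H](O1)[C@@](C)(OC(C)=O)CCC[C@H](C)[C@H]2OC(C)(C)O[C@@H]2CO[Si](CC)(CC)CC | intermediate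
18 | 1,2,4-trioxolane (ozonide) of the vinyl group of 17 | C1(OCOO1)[C@]2(C)CC[C@@H](O2)[C@@](C)(OC(C)=O)CCC[C@H](C)[C@H]3OC(C)(C)O[C@@H]3CO[Si](CC)(CC)CC | intermediate
19 | (2S,5R)-5-[(2S,6S)-2-acetoxy-6-[(4R,5R)-2,2-dimethyl-5-{[(triethylsilyl)oxy]methyl}-1,3-dioxolan-4-yl]heptan-2-yl]-2-methyloxolane-2-carbaldehyde | O=C[C@]1(C)CC[C@@H](O1)[C@@](C)(OC(C)=O)CCC[C@H](C)[C@H]2OC(C)(C)O[C@@H]2CO[Si](CC)(CC)CC | intermediate
20 | (4S,5R)-5-[(2S,6S)-6-acetoxy-6-[(2R,5S)-5-formyl-5-methyloxolan-2-yl]heptan-2-yl]-2,2-dimethyl-1,3-dioxolane-4-carbaldehyde | O=C[C@]1(C)CC[C@@H](O1)[C@@](C)(OC(C)=O)CCC[C@H](C)[C@H]2OC(C)(C)O[C@@H]2C=O | intermediate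
21 | methyl acrylate | C=CC(=O)OC | starting material
22 | Morita–Baylis–Hillman alcohol with C3 aldehyde (C1 epimers; other centres as in 20) | C=C(C(=O)OC)C(O)[C@H]1OC(C)(C)O[C@@H]1[C@@H](C)CCC[C@](C)(OC(C)=O)[C@H]2CC[C@](C)(O2)C=O | intermediate
23 | Morita–Baylis–Hillman tert-butyl carbonate with C3 aldehyde (C1 epimers) | C=C(C(=O)OC)C(OC(=O)OC(C)(C)C)[C@H]1OC(C)(C)O[C@@H]1[C@@H](C)CCC[C@](C)(OC(C)=O)[C@H]2CC[C@](C)(O2)C=O | intermediate
24 | seco carbonate with allyl β-keto ester terminus (C1 epimers) | C=C(C(=O)OC)C(OC(=O)OC(C)(C)C)[C@H]1OC(C)(C)O[C@@H]1[C@@H](C)CCC[C@](C)(OC(C)=O)[C@H]2CC[C@](C)(O2)C(=O)CC(=O)OCC=C | intermediate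
25 | methyl (1S,4S,7R,8S,12S,13R,14R)-8-acetoxy-4,7-epoxy-13,14-(isopropylidenedioxy)-3-oxo-2-(prop-2-enyloxycarbonyl)cembr-15(17)-en-16-oate (C2 epimers) | C=C(C(=O)OC)[C@H]1[C@H]3OC(C)(C)O[C@@H]3[C@@H](C)CCC[C@](C)(OC(C)=O)[C@H]2CC[C@](C)(O2)C(=O)C1C(=O)OCC=C | intermediate
26 | 2-carboxy analogue of 25 (β-keto acid, C2 epimers) | C=C(C(=O)OC)[C@H]1[C@H]3OC(C)(C)O[C@@H]3[C@@H](C)CCC[C@](C)(OC(C)=O)[C@H]2CC[C@](C)(O2)C(=O)C1C(=O)O | intermediate
27 | methyl (1S,4S,7R,8S,12S,13R,14R)-8-acetoxy-4,7-epoxy-13,14-(isopropylidenedioxy)-3-oxocembr-15(17)-en-16-oate | C=C(C(=O)OC)[C@H]1[C@H]3OC(C)(C)O[C@@H]3[C@@H](C)CCC[C@](C)(OC(C)=O)[C@H]2CC[C@](C)(O2)C(=O)C1 | intermediate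
28 | methyl (1S,4S,7R,8S,12S,13R,14R)-8-acetoxy-4,7-epoxy-13,14-dihydroxy-3-oxocembr-15(17)-en-16-oate | C=C(C(=O)OC)[C@H]1[C@@H](O)[C@H](O)[C@@H](C)CCC[C@](C)(OC(C)=O)[C@H]2CC[C@](C)(O2)C(=O)C1 | intermediate
29 | (1S,4S,7R,8S,12S,13R,14R)-8-acetoxy-4,7-epoxy-13-hydroxy-3-oxocembr-15(17)-en-16,14-olide | C=C1C(=O)O[C@H]2[C@H](O)[C@@H](C)CCC[C@](C)(OC(C)=O)[C@H]3CC[C@](C)(O3)C(=O)C[C@@H]12 | intermediate
30 | (1S,4S,7R,8S,12S,13R,14R)-8,13-diacetoxy-4,7-epoxy-3-oxocembr-15(17)-en-16,14-olide | C=C1C(=O)O[C@H]2[C@H](OC(C)=O)[C@@H](C)CCC[C@](C)(OC(C)=O)[C@H]3CC[C@](C)(O3)C(=O)C[C@@H]12 | intermediate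
31 | (1S,3R,4S,7R,8S,12S,13R,14R)-8,13-diacetoxy-4,7-epoxy-3-hydroxycembr-15(17)-en-16,14-olide (CID10479028) | C=C1C(=O)O[C@H]2[C@H](OC(C)=O)[C@@H](C)CCC[C@](C)(OC(C)=O)[C@H]3CC[C@](C)(O3)[C@H](O)C[C@@H]12 | target

**Step count and risks**

Total: 19 steps. Longest linear sequence: 16 steps (7 → 31, steps 4–19); the linalool branch is 3 steps to epoxide 6.

1. Step 15 (proposed new method). Chain growth may outrun ring closure, the enolate may attack C17 and give the 16-membered isomer, or facial control at C1 may be lost when catalyst and C14 bias disagree. The fallback sets out from dialdehyde 20 and rejoins the route at 25, using known reaction types. Knoevenagel condensation of the unhindered C1 aldehyde of 20 with trimethyl phosphonoacetate (piperidine, AcOH) would give the alkylidene phosphonoacetate F1. Roskamp homologation of the remaining C3 aldehyde (allyl diazoacetate, SnCl2) would give the β-keto ester F2. Intramolecular Michael addition of the β-keto ester to the doubly activated alkene (Cs2CO3, MeCN, high dilution), a base-mediated conjugate ring closure of an established type, would form C1–C2 and give the macrocyclic phosphonate F3. Horner–Wadsworth–Emmons reaction of F3 with formaldehyde (K2CO3, aqueous CH2O) would then unveil the 2-methylene ester and deliver 25. In this variant C1 is set by the C14 dioxolane alone.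

2. Step 4. The Felkin preference of aldehyde 7 opposes the reagent, so facial selectivity may be poor in this mismatched pairing. The fallback sets out from 7 and rejoins at 9. The matched reagent, (E)-crotyl-B(Ipc)2 of the (+)-α-pinene series [from (−)-Ipc2BOMe], adds to the Si (Felkin) face of 7. After oxidative work-up of the borinate ester F4 it should give the 12,13-anti-13,14-anti alcohol F5 with high selectivity. Mitsunobu inversion at C13 (4-nitrobenzoic acid, PPh3, DIAD) would give the 4-nitrobenzoate F6, and methanolysis (K2CO3, MeOH) would give 9.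

3. Step 19. The macrocycle conformation may override the zinc chelate and deliver hydride to the wrong face, or hydride may add 1,4 to the methylene lactone. The fallback sets out from 30 and ends at 31 by catalyst control instead of chelate control: Corey–Bakshi–Shibata reduction [(S)-2-methyl-CBS-oxazaborolidine, catecholborane, PhMe, −78 °C]. The oxazaborolidine distinguishes the fully substituted C4 side from the C2 methylene side and should give 3R, and boranes of this kind do not reduce the unsaturated lactone. No new compound is made.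

**Further compounds**

F1 | step 15 | alkylidene phosphonoacetate at C1 with C3 aldehyde (alkene geometry undefined; other centres as in 20) | COC(=O)C(=C[C@H]1OC(C)(C)O[C@@H]1[C@@H](C)CCC[C@](C)(OC(C)=O)[C@H]2CC[C@](C)(O2)C=O)P(=O)(OC)OC
F2 | step 15 | alkylidene phosphonoacetate at C1 with allyl β-keto ester at C3 | COC(=O)C(=C[C@H]1OC(C)(C)O[C@@H]1[C@@H](C)CCC[C@](C)(OC(C)=O)[C@H]2CC[C@](C)(O2)C(=O)CC(=O)OCC=C)P(=O)(OC)OC
F3 | step 15 | macrocyclic phosphonate, 25 with CH(CO2Me)P(O)(OMe)2 at C1 in place of the propenoate (C2 and C15 epimers) | COC(=O)C([C@H]1[C@H]3OC(C)(C)O[C@@H]3[C@@H](C)CCC[C@](C)(OC(C)=O)[C@H]2CC[C@](C)(O2)C(=O)C1C(=O)OCC=C)P(=O)(OC)OC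
F4 | step 4 | diisopinocampheylborinate ester of F5 ((+)-α-pinene series) | C=C[C@H](C)[C@H](OB([C@@H]2C[C@@H]3C[C@H]([C@H]2C)C3(C)C)[C@@H]4C[C@@H]5C[C@H]([C@H]4C)C5(C)C)[C@H]1COC(C)(C)O1
F5 | step 4 | (1S,2S)-1-[(4R)-2,2-dimethyl-1,3-dioxolan-4-yl]-2-methylbut-3-en-1-ol | C=C[C@H](C)[C@H](O)[C@H]1COC(C)(C)O1
F6 | step 4 | (1R,2S)-1-[(4R)-2,2-dimethyl-1,3-dioxolan-4-yl]-2-methylbut-3-en-1-yl 4-nitrobenzoate | C=C[C@H](C)[C@@H](OC(=O)c2ccc(cc2)[N+](=O)[O-])[C@H]1COC(C)(C)O1
F0 | step 19 | none | none
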